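**Retrosynthetic overview**

1. Chain numbering used throughout: C1=C2 vinyl, C3 carbinol, C6 ring CH, C7 ring C(CH3)–O, C8 and C9 ring CH2, C10 ring CH–O, C11 quaternary ring carbon, C14 CHBr, C15 CMe2Cl. The target comes from its tertiary silyl ether by desilylation.
2. The silyl ether comes from an acyclic (6Z)-alkene/(10R,11S)-epoxide in one Lewis-acid cascade. The C6–C11 bond closes the cyclohexane ring first, then O–C7 closes the oxolane bridge, so both rings, the quaternary C11 and all four ring stereocentres arise in one operation.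
3. Enabling feature: the oxolane ring C6–C11–C10–O–C7 of the 7-oxabicyclo[2.2.1]heptane is the formal (3+2) adduct of a C10–C11 epoxide and a C6=C7 alkene. C11 and C7 are both fully substituted, and the oxygen on C10 lies 1,4 to C7 across the six-membered ring.
4. The acyclic precursor comes from a B-alkyl Suzuki union (C7–C8) of a (Z)-alkenyl iodide, made from (S)-linalool (C3 centre, 6Z geometry), with a vinyl epoxide that already carries the CHBr–CMe2Cl terminus.
5. The vinyl epoxide comes from neryl acetate: Shi epoxidation, Markovnikov HBr opening and a 1,2-bromine shift set C14 and the Br/Cl pair, and Sharpless epoxidation of the (Z)-allylic alcohol sets C10 and C11.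

Key step: step 12

Remark: (S)-(+)-linalool is assumed to be purchased in enantiomerically enriched form; it is the only source of the C3 configuration.

**Route**

Step 1
Reactants: 1 neryl acetate, (2Z)-3,7-dimethylocta-2,6-dien-1-yl acetate
Product: 2 (2Z)-5-[(2R)-3,3-dimethyloxiran-2-yl]-3-methylpent-2-en-1-yl acetate
Conditions: Shi ketone from D-fructose (1,2:4,5-di-O-isopropylidene-β-D-erythro-2,3-hexodiulo-2,6-pyranose, 30 mol %), Oxone (2KHSO5·KHSO4·K2SO4), K2CO3, Bu4NHSO4 (cat.), MeCN/dimethoxymethane/aq. Na2B4O7 buffer, 0 °C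
Reagents that add atoms: Oxone, active component potassium peroxymonosulfate, [K+].[O-]S(=O)(=O)OO
Why: Shi epoxidation: the chiral dioxirane should epoxidise only the electron-rich distal trisubstituted alkene (the proximal one is deactivated by the allylic acetate), and the D-fructose-derived ketone sets the (R) configuration at the epoxide CH that later becomes C14.

Step 2
Reactants: 2 (2Z)-5-[(2R)-3,3-dimethyloxiran-2-yl]-3-methylpent-2-en-1-yl acetate
Product: 3 (2Z,6R)-7-bromo-6-hydroxy-3,7-dimethyloct-2-en-1-yl acetate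
Conditions: 48 % aq. HBr (1.2 equiv), Et2O, −15 °C
Reagents that add atoms: hydrogen bromide, Br
Why: Markovnikov (borderline SN1) hydrobromic acid opening of a trisubstituted epoxide delivers bromide to the tertiary carbon, with the secondary C–O bond and its (R) configuration left untouched.

Step 3
Reactants: 3 (2Z,6R)-7-bromo-6-hydroxy-3,7-dimethyloct-2-en-1-yl acetate
Product: 6 (2Z,6S)-6-bromo-7-chloro-3,7-dimethyloct-2-en-1-yl acetate, via alkoxyphosphonium chloride 4 (not isolated), via bromonium chloride 5 (not isolated)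
Conditions: PPh3, CCl4, CH2Cl2, 0 °C → rt
Reagents that add atoms: carbon tetrachloride, ClC(Cl)(Cl)Cl
Why: Appel activation with neighbouring-group participation: the tertiary bromine displaces the oxyphosphonium group from the rear to give bromonium ion 5 (inversion at the CH carbon, R to S) and chloride reopens it at the tertiary carbon, so a stereospecific 1,2-bromine shift installs the CHBr–CMe2Cl pair.

Step 4
Reactants: 6 (2Z,6S)-6-bromo-7-chloro-3,7-dimethyloct-2-en-1-yl acetate
Product: 7 (2Z,6S)-6-bromo-7-chloro-3,7-dimethyloct-2-en-1-ol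
Conditions: K2CO3 (0.2 equiv), MeOH, 0 °C
Reagents that add atoms: none
Why: Base-catalysed transesterification (methanolysis) of the acetate under conditions too mild for elimination at the halogenated terminus, with no stereocentre involved.

Step 5
Reactants: 7 (2Z,6S)-6-bromo-7-chloro-3,7-dimethyloct-2-en-1-ol
Product: 8 {(2R,3S)-3-[(3S)-3-bromo-4-chloro-4-methylpentyl]-3-methyloxiran-2-yl}methanol
Conditions: Ti(OiPr)4 (10 mol %), D-(−)-diethyl tartrate (12 mol %), t-BuOOH (decane), 4 Å molecular sieves, CH2Cl2, −20 °C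
Reagents that add atoms: tert-butyl hydroperoxide, CC(C)(C)OO
Why: Sharpless asymmetric epoxidation of the (Z)-allylic alcohol, in which D-(−)-tartrate directs oxygen to the face giving the (2R,3S) cis-epoxide under reagent control (the remote C–Br centre has no influence), fixing the future C10 and C11.

Step 6
Reactants: 8 {(2R,3S)-3-[(3S)-3-bromo-4-chloro-4-methylpentyl]-3-methyloxiran-2-yl}methanol
Product: 9 (2S,3S)-3-[(3S)-3-bromo-4-chloro-4-methylpentyl]-3-methyloxirane-2-carbaldehyde
Conditions: PhI(OAc)2, TEMPO (10 mol %), CH2Cl2, rt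
Reagents that add atoms: none
Why: Oxoammonium (TEMPO) oxidation of the primary alcohol stops at the aldehyde and tolerates the epoxide and both halides, and the non-enolisable epoxide carbon keeps its configuration (the descriptor changes only through ligand priority).

Step 7
Reactants: 9 (2S,3S)-3-[(3S)-3-bromo-4-chloro-4-methylpentyl]-3-methyloxirane-2-carbaldehyde
Product: 10 (2S,3R)-2-[(3S)-3-bromo-4-chloro-4-methylpentyl]-2-methyl-3-vinyloxirane
Conditions: Ph3PCH3Br, KN(SiMe3)2, THF, −78 → 0 °C
Reagents that add atoms: methyltriphenylphosphonium bromide, C[P+](c1ccccc1)(c1ccccc1)c1ccccc1.[Br-]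
Why: Wittig methylenation of the epoxy aldehyde at low temperature adds the C8 carbon as a terminal alkene, the ylide being consumed by the aldehyde faster than it can act as a base toward the alkyl halides.

Step 8
Reactants: 11 (S)-(+)-linalool, (3S)-3,7-dimethylocta-1,6-dien-3-ol
Product: 12 tert-butyl{[(3S)-3,7-dimethylocta-1,6-dien-3-yl]oxy}dimethylsilane
Conditions: TBSOTf, 2,6-lutidine, CH2Cl2, 0 °C → rt
Reagents that add atoms: tert-butyldimethylsilyl triflate, CC(C)(C)[Si](C)(C)OS(=O)(=O)C(F)(F)F
Why: Silylation of the hindered tertiary alcohol with the silyl triflate and a hindered base, which masks the carbinol (C3, from the chiral pool) against ionisation and cation capture in step 12.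

Step 9
Reactants: 12 tert-butyl{[(3S)-3,7-dimethylocta-1,6-dien-3-yl]oxy}dimethylsilane
Product: 14 (4S)-4-[(tert-butyldimethylsilyl)oxy]-4-methylhex-5-enal, via ozonide 13 (not isolated)
Conditions: O3 (1 equiv, Sudan Red 7B end point), CH2Cl2, −78 °C; then PPh3, −78 °C → rt
Reagents that add atoms: ozone, [O-][O+]=O
Why: Ozonolysis with reductive work-up, chemoselective for the trisubstituted alkene over the electron-poorer, hindered vinyl group when ozone is limited to one equivalent.

Step 10
Reactants: 14 (4S)-4-[(tert-butyldimethylsilyl)oxy]-4-methylhex-5-enal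
Product: 15 tert-butyl{[(3S,6Z)-7-iodo-3-methylocta-1,6-dien-3-yl]oxy}dimethylsilane
Conditions: [Ph3PEt]I, n-BuLi, THF, 0 °C; I2, −78 °C; NaN(SiMe3)2, −78 °C; then 14, −78 → −20 °C
Reagents that add atoms: ethyltriphenylphosphonium iodide, CC[P+](c1ccccc1)(c1ccccc1)c1ccccc1.[I-]; iodine, [I][I]
Why: Stork–Zhao olefination (Wittig reaction of the α-iodo ylide) gives the (Z)-2-iodoalkene through the kinetically favoured cis-oxaphosphetane, which fixes the later 6Z geometry.

Step 11
Reactants: 10 (2S,3R)-2-[(3S)-3-bromo-4-chloro-4-methylpentyl]-2-methyl-3-vinyloxirane; 15 tert-butyl{[(3S,6Z)-7-iodo-3-methylocta-1,6-dien-3-yl]oxy}dimethylsilane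
Product: 17 tert-butyl{[(3S,6Z)-9-{(2R,3S)-3-[(3S)-3-bromo-4-chloro-4-methylpentyl]-3-methyloxiran-2-yl}-3,7-dimethylnona-1,6-dien-3-yl]oxy}dimethylsilane, via alkylborane 16 (not isolated)
Conditions: 10, 9-BBN, THF, 0 °C → rt; aq. Cs2CO3; then 15, Pd(dppf)Cl2 (5 mol %), AsPh3 (10 mol %), DMF, rt
Reagents that add atoms: none
Why: Anti-Markovnikov hydroboration of the terminal alkene followed by B-alkyl Suzuki–Miyaura coupling with the alkenyl iodide, which proceeds with retention of the Z geometry at room temperature and leaves the epoxide, the alkyl halides and the silyl ether untouched.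

Step 12
Reactants: 17 tert-butyl{[(3S,6Z)-9-{(2R,3S)-3-[(3S)-3-bromo-4-chloro-4-methylpentyl]-3-methyloxiran-2-yl}-3,7-dimethylnona-1,6-dien-3-yl]oxy}dimethylsilane
Product: 19 tert-butyl{[(3S)-5-{(1S,2S,3S,4R)-3-[(3S)-3-bromo-4-chloro-4-methylpentyl]-1,3-dimethyl-7-oxabicyclo[2.2.1]heptan-2-yl}-3-methylpent-1-en-3-yl]oxy}dimethylsilane, via zwitterionic cyclohexyl cation 18 (not isolated)
Conditions: BF3·OEt2 (0.3 equiv), CH2Cl2, −78 °C; Et3N quench
Reagents that add atoms: none
Why: BF3 coordinates the epoxide oxygen, the C6=C7 alkene attacks the tertiary epoxide carbon C11 anti to the breaking C11–O bond to give the tertiary C7 cation 18, and the boron-bound C10 oxygen then captures C7 across the ring and releases BF3. This is the epoxide-initiated cation–olefin cyclisation with internal alkoxide termination, the reaction type that converts terminal epoxy-olefins of the geranyl type into 7-oxabicyclo[2.2.1]heptanes, and it amounts to an intramolecular formal (3+2) addition of the epoxide C–O unit across the alkene. The cyclohexane closes through the C6–C11 bond by 6-endo-trig attack of the alkene with the epoxide opened at its more substituted carbon (oxygen kept on the new ring), and the oxolane closes by transannular 1,4 capture of C7 by oxygen through a boat conformer of 18. C11 is set by stereospecific inversion of the (11S) epoxide carbon, so the (Z)-epoxide places the halogenated chain cis to oxygen (exo); C6 is set by the chair transition state, in which the 6Z geometry forces the C5 chain axial and therefore trans to the C10 oxygen (endo); C7 can only form with the bridge cis to C10, and C10 is carried through unchanged. The step needs Markovnikov epoxide opening, chair rather than boat folding, and oxygen capture rather than proton loss, 1,2-shift or capture by a side chain: the fully substituted C11 and C7 secure the first, and the electron-poor bromochloro chain, the bulky tertiary silyl ether, the equatorial (non-aligned) C6–H of 18 and the low temperature are relied on for the others.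

Step 13
Reactants: 19 tert-butyl{[(3S)-5-{(1S,2S,3S,4R)-3-[(3S)-3-bromo-4-chloro-4-methylpentyl]-1,3-dimethyl-7-oxabicyclo[2.2.1]heptan-2-yl}-3-methylpent-1-en-3-yl]oxy}dimethylsilane
Product: 20 (3S)-5-{(1S,2S,3S,4R)-3-[(3S)-3-bromo-4-chloro-4-methylpentyl]-1,3-dimethyl-7-oxabicyclo[2.2.1]heptan-2-yl}-3-methylpent-1-en-3-ol
Conditions: HF·pyridine, pyridine, THF, 0 °C → rt
Reagents that add atoms: none
Why: Fluoride-mediated cleavage of the tertiary silyl ether under buffered conditions that leave the tertiary allylic alcohol, the alkyl halides and the bridged ether intact, with no stereocentre affected.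

**Compound list**

1 | neryl acetate, (2Z)-3,7-dimethylocta-2,6-dien-1-yl acetate | CC(=O)OC/C=C(/C)CCC=C(C)C | starting material
2 | (2Z)-5-[(2R)-3,3-dimethyloxiran-2-yl]-3-methylpent-2-en-1-yl acetate | CC(=O)OC/C=C(/C)CC[C@H]1OC1(C)C | intermediate
3 | (2Z,6R)-7-bromo-6-hydroxy-3,7-dimethyloct-2-en-1-yl acetate | CC(=O)OC/C=C(/C)CC[C@@H](O)C(C)(C)Br | intermediate
4 | {[(2Z,6R)-1-acetoxy-7-bromo-3,7-dimethyloct-2-en-6-yl]oxy}triphenylphosphonium chloride | CC(=O)OC/C=C(/C)CC[C@@H](O[P+](c1ccccc1)(c1ccccc1)c1ccccc1)C(C)(C)Br.[Cl-] | intermediate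
5 | (2Z)-5-[(2S)-3,3-dimethylbromiran-1-ium-2-yl]-3-methylpent-2-en-1-yl acetate chloride | CC(=O)OC/C=C(/C)CC[C@@H]1[Br+]C1(C)C.[Cl-] | intermediate
6 | (2Z,6S)-6-bromo-7-chloro-3,7-dimethyloct-2-en-1-yl acetate | CC(=O)OC/C=C(/C)CC[C@H](Br)C(C)(C)Cl | intermediate
7 | (2Z,6S)-6-bromo-7-chloro-3,7-dimethyloct-2-en-1-ol | OC/C=C(/C)CC[C@H](Br)C(C)(C)Cl | intermediate
8 | {(2R,3S)-3-[(3S)-3-bromo-4-chloro-4-methylpentyl]-3-methyloxiran-2-yl}methanol | OC[C@H]1O[C@@]1(C)CC[C@H](Br)C(C)(C)Cl | intermediate
9 | (2S,3S)-3-[(3S)-3-bromo-4-chloro-4-methylpentyl]-3-methyloxirane-2-carbaldehyde | O=C[C@H]1O[C@@]1(C)CC[C@H](Br)C(C)(C)Cl | intermediate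
10 | (2S,3R)-2-[(3S)-3-bromo-4-chloro-4-methylpentyl]-2-methyl-3-vinyloxirane | C=C[C@H]1O[C@@]1(C)CC[C@H](Br)C(C)(C)Cl | intermediate
11 | (S)-(+)-linalool, (3S)-3,7-dimethylocta-1,6-dien-3-ol | C=C[C@@](C)(O)CCC=C(C)C | starting material
12 | tert-butyl{[(3S)-3,7-dimethylocta-1,6-dien-3-yl]oxy}dimethylsilane | C=C[C@@](C)(O[Si](C)(C)C(C)(C)C)CCC=C(C)C | intermediate
13 | tert-butyl{[(3S)-5-(5,5-dimethyl-1,2,4-trioxolan-3-yl)-3-methylpent-1-en-3-yl]oxy}dimethylsilane (ozonide, both epimers at the trioxolane CH) | C=C[C@@](C)(O[Si](C)(C)C(C)(C)C)CCC1OOC(C)(C)O1 | intermediate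
14 | (4S)-4-[(tert-butyldimethylsilyl)oxy]-4-methylhex-5-enal | C=C[C@@](C)(O[Si](C)(C)C(C)(C)C)CCC=O | intermediate
15 | tert-butyl{[(3S,6Z)-7-iodo-3-methylocta-1,6-dien-3-yl]oxy}dimethylsilane | C=C[C@@](C)(O[Si](C)(C)C(C)(C)C)CC/C=C(/C)I | intermediate
16 | 9-{2-[(2R,3S)-3-[(3S)-3-bromo-4-chloro-4-methylpentyl]-3-methyloxiran-2-yl]ethyl}-9-borabicyclo[3.3.1]nonane | B1(CC[C@H]2O[C@@]2(C)CC[C@H](Br)C(C)(C)Cl)C2CCCC1CCC2 | intermediate
17 | tert-butyl{[(3S,6Z)-9-{(2R,3S)-3-[(3S)-3-bromo-4-chloro-4-methylpentyl]-3-methyloxiran-2-yl}-3,7-dimethylnona-1,6-dien-3-yl]oxy}dimethylsilane | C=C[C@@](C)(O[Si](C)(C)C(C)(C)C)CC/C=C(/C)CC[C@H]1O[C@@]1(C)CC[C@H](Br)C(C)(C)Cl | intermediate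
18 | zwitterion after C6–C11 closure: cyclohexane with a carbocation at C7 (bearing CH3), O–BF3(−) on C10, C11 bearing CH3 and the bromochloroalkyl chain cis to that oxygen, and C6 bearing the silyloxyalkenyl chain trans to it | C=C[C@@](C)(O[Si](C)(C)C(C)(C)C)CC[C@@H]1[C+](C)CC[C@@H](O[B-](F)(F)F)[C@@]1(C)CC[C@H](Br)C(C)(C)Cl | intermediate
19 | tert-butyl{[(3S)-5-{(1S,2S,3S,4R)-3-[(3S)-3-bromo-4-chloro-4-methylpentyl]-1,3-dimethyl-7-oxabicyclo[2.2.1]heptan-2-yl}-3-methylpent-1-en-3-yl]oxy}dimethylsilane | C=C[C@@](C)(O[Si](C)(C)C(C)(C)C)CC[C@H]1[C@](C)(CC[C@H](Br)C(C)(C)Cl)[C@H]2CC[C@]1(C)O2 | intermediate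
20 | (3S)-5-{(1S,2S,3S,4R)-3-[(3S)-3-bromo-4-chloro-4-methylpentyl]-1,3-dimethyl-7-oxabicyclo[2.2.1]heptan-2-yl}-3-methylpent-1-en-3-ol | C=C[C@@](C)(O)CC[C@H]1[C@](C)(CC[C@H](Br)C(C)(C)Cl)[C@H]2CC[C@]1(C)O2 | target

**Step count and risks**

Total steps: 13. Longest linear sequence: 10 steps (steps 1–7, then 11–13, from neryl acetate).

Steps most likely to fail:

Step 12. The C7 cation may be discharged by proton loss or a 1,2-shift before the C–O bond closes, the chain may fold through a boat (epimer at C6), or the tertiary allylic silyl ether may ionise or capture the cation. The fallback separates the two ring closures and sets out from 17. Cyclisation with MeAlCl2 (CH2Cl2, −94 °C), whose aluminium-bound alkoxide is a poor nucleophile, should end by proton loss and give the methylidenecyclohexanol 2-[(3S)-3-bromo-4-chloro-4-methylpentyl]-3-{(3S)-3-[(tert-butyldimethylsilyl)oxy]-3-methylpent-4-en-1-yl}-2-methyl-4-methylidenecyclohexan-1-ol F1 (ring configuration as in 18). Intramolecular Markovnikov alkoxymercuration with Hg(OCOCF3)2 (CH2Cl2, 0 °C), which passes through a mercurinium ion and not a free cation, would then close the oxygen bridge to the bridgehead (trifluoroacetoxymercurio)methyl analogue of 19 F2 (not isolated). Demercuration with NaBH4/NaOH turns the CH2Hg group into the bridgehead methyl and comes back to the route at 19.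

Step 11. The borane may open the allylic epoxide reductively in the SN2' sense, or residual vinyl epoxide may be ionised by zerovalent palladium. The fallback sets out from epoxy alcohol 8 and avoids the vinyl epoxide altogether. Iodination (iodine, PPh3, imidazole) would give (2S,3S)-2-[(3S)-3-bromo-4-chloro-4-methylpentyl]-3-(iodomethyl)-2-methyloxirane F3. C8 would then be introduced already bearing boron by deborylative alkylation with bis(pinacolboryl)methane, CH2(Bpin)2, and NaOtBu (THF, rt), giving 2-{2-[(2R,3S)-3-[(3S)-3-bromo-4-chloro-4-methylpentyl]-3-methyloxiran-2-yl]ethyl}-4,4,5,5-tetramethyl-1,3,2-dioxaborolane F4. Suzuki–Miyaura coupling of F4 with 15 (Pd(OAc)2, RuPhos, K3PO4, toluene/H2O) comes back to the route at 17.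

Step 3. Direct SN2 chlorination may compete with bromine participation, chloride may open the bromonium ion at the wrong carbon, or elimination to an allylic bromide may take over. The fallback sets out from epoxide 2 and bypasses step 2 as well. Opening with bromide in the SN2 sense at the secondary carbon (Li2NiBr4, THF; inversion, R to S) would give (2Z,6S)-6-bromo-7-hydroxy-3,7-dimethyloct-2-en-1-yl acetate F5. Replacement of its tertiary hydroxyl by chloride (HCl in dioxane, CH2Cl2, 0 °C), with ionisation assisted by the neighbouring bromine and retention at CHBr, comes back to the route at 6.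

**Further compounds**

F1 | step 12 | 2-[(3S)-3-bromo-4-chloro-4-methylpentyl]-3-{(3S)-3-[(tert-butyldimethylsilyl)oxy]-3-methylpent-4-en-1-yl}-2-methyl-4-methylidenecyclohexan-1-ol, ring configuration as in 18 | C=C[C@@](C)(O[Si](C)(C)C(C)(C)C)CC[C@@H]1C(=C)CC[C@@H](O)[C@@]1(C)CC[C@H](Br)C(C)(C)Cl
F2 | step 12 | compound 19 with its bridgehead methyl replaced by CH2HgOCOCF3 (organomercurial, not isolated) | C=C[C@@](C)(O[Si](C)(C)C(C)(C)C)CC[C@H]1[C@](C)(CC[C@H](Br)C(C)(C)Cl)[C@H]2CC[C@]1(C[Hg]OC(=O)C(F)(F)F)O2
F3 | step 11 | (2S,3S)-2-[(3S)-3-bromo-4-chloro-4-methylpentyl]-3-(iodomethyl)-2-methyloxirane | IC[C@H]1O[C@@]1(C)CC[C@H](Br)C(C)(C)Cl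
F4 | step 11 | 2-{2-[(2R,3S)-3-[(3S)-3-bromo-4-chloro-4-methylpentyl]-3-methyloxiran-2-yl]ethyl}-4,4,5,5-tetramethyl-1,3,2-dioxaborolane | CC1(C)OB(CC[C@H]2O[C@@]2(C)CC[C@H](Br)C(C)(C)Cl)OC1(C)C
F5 | step 3 | (2Z,6S)-6-bromo-7-hydroxy-3,7-dimethyloct-2-en-1-yl acetate | CC(=O)OC/C=C(/C)CC[C@H](Br)C(C)(C)O
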